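Remarks on the chemistry (conventions and assumptions)
- Ring positions are cited in daucane numbering: C1 (quaternary, carries methyl C15), C2, C3, C4 (carbinol with isopropyl), C5 (ring-fusion CH), C6 (ester carbinol), C7, C8 (carries C14), C9 (allylic carbinol), C10. α is the face of H-5, β the face of C15. The target is (1R,4R,5S,6S,9S) in this numbering.
- Compounds 1, 4 and 13, vinylboronic acid pinacol ester, p-ABSA and both enantiomers of Rh2(DOSP)4 are assumed to be commercial.
- The sense of asymmetric induction in step 4 is a prediction from the accepted model for this catalyst family; the other catalyst enantiomer is used if the sense proves opposite.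

## The problem

The target is a trans-fused bicyclo[5.3.0]decane: a cyclopentane (C1–C5) and a cycloheptane (C1, C5–C10) share the quaternary C1 (methyl) and C5 (H), with H-5 anti to the methyl group. Four contiguous stereocentres surround the ring fusion (C1, C4, C5, C6) and a fifth (C9) is remote. The C4 hydroxyl is cis to the methyl group, and the C6 and C9 oxygens both lie on the α-face with H-5. Only C1 cannot be corrected once made, so it should be set first and then used to control the others. The seven-membered ring is functionalised at three of its carbons: a homoallylic aryl ester at C6, an exocyclic methylene at C8 and an allylic alcohol at C9. The feature that makes the key step possible is the array C1–C5–C6–C7 joined through C7–C8 and C1–C10 to the unit C8(C14)–C9–C10. This is the imprint of a 1-vinylcyclopentene (C1=C5–C6=C7) united with a vinylcarbene whose carbene carbon C8 carries a carboxyl carbon (C14) and whose vinyl group is C9=C10. Groups that do not survive rough treatment are the tertiary alcohol β to the C6 oxygen (elimination or retro-aldol at any ketone stage), the allylic alcohol beside a 1,1-disubstituted alkene, the aryl ester with its free phenol, and the C8 alkene, which moves into conjugation if C6 or C9 becomes a ketone.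

## Retrosynthesis

**20 ⇒ 17 ⇒ 16 (C9–O bond).** The C9–O bond is cut by reading the allylic alcohol as the product of a [2,3] shift of the allylic sulfoxide 17, itself the S-oxide of thioether 16. The neighbouring cut, reduction of a C9 ketone, would let hydride enter from the open α-face and leave the hydroxyl on the wrong β-face, and the ketone would draw the C8 alkene into conjugation. The precursor has one stereocentre fewer and only a trisubstituted alkene. The forward reaction must deliver oxygen to the α-face of C9 and free the phenol without touching the C6 ester.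

**16 ⇒ 12 + 14 (ester C–O bond).** The ester bond is cut late because an aryl ester would not survive the hydride and organometallic steps. Acid 14 carries the phenol as an acetate. The forward reaction must acylate the hindered secondary C6 hydroxyl of 12 and leave the tertiary C4 hydroxyl alone.

**12 ⇒ 11 (C4–isopropyl bond).** Cutting this bond removes three carbons and one stereocentre and leaves cyclopentanone 11. It is preferred over carrying the tertiary alcohol from the start, because in 11 the adjacent C5 substituent and the C15 methyl group both shield the β-face, so the nucleophile is steered to the α-face. The forward reaction needs a non-basic isopropyl nucleophile.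

**11 ⇒ 10 ⇒ 9 ⇒ 8 (functional-group changes only).** The C4 carbonyl comes from the dioxolane of 10, the C14–S bond from the primary allylic alcohol of 9, and that alcohol from the methyl ester of 8. The thioether is put in before the ketone is unmasked so that the only free hydroxyl in 11 is the one at C6. All functionality of the seven-membered ring is thus traced back to one ester and one alcohol.

**8 ⇒ 7 (C5–H and C6–O bonds).** Both bonds are cut together as a retro-hydroboration of the C5=C6 alkene of 7. This is preferred over a C6 ketone, whose reduction by external hydride would place the hydroxyl on the β-face and whose enolisation toward C7 would move the C8=C9 alkene. The precursor loses two stereocentres. The forward reaction must add from the α-face and spare the enoate.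

**7 ⇒ 3 + 5 via 6 (C1–C10 and C7–C8 bonds; the key cut).** Cutting these two bonds takes the seven-membered ring apart into the achiral monocyclic diene 3 and the four-carbon diazo ester 5. Against the neighbouring cuts (C8=C9 by metathesis, C8–C9 by carbonyl addition), this one forms the ring, the quaternary stereocentre, the C14 branch and both ring alkenes in one operation. The forward reaction must cyclopropanate only the vinyl group of 3, give the cis-divinylcyclopropane 6, carry out the Cope rearrangement at a fully substituted terminus, and do so under catalyst control of the absolute configuration.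

**3 ⇒ 2 ⇒ 1 and 5 ⇒ 4.** Diene 3 is cut at the vinyl–ring bond to alkenyl bromide 2, the ketal of bromo-enone 1. The ketal makes the diene electron-rich and makes the two faces at C4 alike. Diazo ester 5 comes from ester 4 by diazo transfer.

## Roads not taken

Alternative 1: The most obvious cut is C8=C9 by ring-closing metathesis, with O-9 and the exocyclic alkene brought in last. The forward key step would close diene A1 with a second-generation Grubbs catalyst to the dauc-8-ene-4,6-diol A2, followed by acylation, α-epoxidation and base-mediated epoxide-to-allylic-alcohol isomerisation. The metathesis forms one bond and no stereocentre, so A1 must already carry C1, C4, C5 and C6 on an open cyclopentane, where enolate trapping has to tell methyl from allyl at C1. The late isomerisation must pick a C14 proton over the C7 and C10 protons, and C14 arrives as an inert methyl group. The chosen plan forms the ring and the quaternary centre together, brings C14 in as an ester that later drives the oxygen transposition, and is several steps shorter.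

Alternative 2: A ring contraction and expansion of a decalin, cutting C1–C5 and reconnecting the migrating carbon to C6. The forward key step would be the semipinacol 1,2-shift of the cis-decalin-diol monomesylate A3 to the hydroazulen-6-one A4, with inversion at the migration terminus. The shift only reshapes an existing bicycle. The cheap angular-methyl octalones that lead to A3 carry their ring-B oxygen on the carbon that becomes C10, so C14 and O-9 would need a carbonyl transposition and a homologation. C6 emerges as a ketone whose reduction by external hydride should give the β-alcohol and whose enolisation endangers any C8 unsaturation. The chosen plan reaches the same ring system with every carbon and oxidation level in place.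

Alternative 3: A chiral-pool five-membered ring joined to a three-carbon linchpin, cutting C6–C7 and C8–C9. (S)-Terpinen-4-ol A5 would be cleaved and re-closed (ozonolysis, aldol condensation) to enal A6, which maps ten carbons and C4 of the target. After elaboration to bromo-aldehyde A7, an intramolecular Nozaki–Hiyama–Kishi reaction (CrCl2, cat. NiCl2) would close C8–C9 and give the exocyclic methylene and the C9 carbinol together. The ring contraction passes through a β-oxygenated aldehyde that tends to eliminate. C1 would have to be made quaternary by addition to a tetrasubstituted enal on the face cis to the isopropyl group, against the steric bias. The ring closure would set C9 with no controlling element, and two aldehydes would have to be told apart. The chosen plan needs no protecting group on carbon-bound oxygen before the last stage and sets every stereocentre from C1.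

Key step: step 4

## Route

Step 1
Reactants: 1 2-bromo-3-methylcyclopent-2-en-1-one
Product: 2 6-bromo-7-methyl-1,4-dioxaspiro[4.4]non-6-ene
Conditions: ethylene glycol, p-TsOH·H2O (cat.), benzene, reflux, Dean–Stark trap
Reagents that add atoms: ethylene glycol, OCCO
Why: Acid-catalysed ketalisation with azeotropic removal of water; with bromine on the α-carbon the double bond stays in place, and the dioxolane masks C4 and removes the electron-withdrawing carbonyl so that the later diene is electron-rich.

Step 2
Reactants: 2 6-bromo-7-methyl-1,4-dioxaspiro[4.4]non-6-ene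
Product: 3 6-ethenyl-7-methyl-1,4-dioxaspiro[4.4]non-6-ene
Conditions: vinylboronic acid pinacol ester, Pd(OAc)2 (cat.), SPhos, K3PO4, toluene/H2O, 80 °C
Reagents that add atoms: 2-ethenyl-4,4,5,5-tetramethyl-1,3,2-dioxaborolane, C=CB1OC(C)(C)C(C)(C)O1
Why: Suzuki–Miyaura coupling; the electron-rich biaryl phosphine helps oxidative addition into the hindered tetrasubstituted alkenyl bromide, and the basic medium keeps the allylic ketal intact.

Step 3
Reactants: 4 methyl but-3-enoate
Product: 5 methyl 2-diazobut-3-enoate
Conditions: p-ABSA, DBU, MeCN, 0 °C; extracted into pentane and used cold at once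
Reagents that add atoms: 4-acetamidobenzenesulfonyl azide (p-ABSA), CC(=O)Nc1ccc(cc1)S(=O)(=O)N=[N+]=[N-]
Why: Regitz diazo transfer: DBU forms the dienolate of the β,γ-unsaturated ester, which takes up N2 at the α-carbon; the vinyl diazo ester tends to electrocyclise to a pyrazole and is therefore not stored.

Step 4
Reactants: 3 6-ethenyl-7-methyl-1,4-dioxaspiro[4.4]non-6-ene; 5 methyl 2-diazobut-3-enoate
Product: 7 methyl (3a'R)-3a'-methyl-2',3',3a',4'-tetrahydro-7'H-spiro[1,3-dioxolane-2,1'-azulene]-6'-carboxylate (daucane positions: C1 quaternary, C5=C6, C8(CO2Me)=C9, C4 ketal), via cis-divinylcyclopropane 6 (not isolated)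
Conditions: Rh2(S-DOSP)4 [dirhodium tetrakis((S)-N-(4-dodecylbenzenesulfonyl)prolinate)] (1 mol %), pentane, −40 °C to rt, slow addition of 5; then toluene, 110 °C
Reagents that add atoms: none
Why: The dirhodium carboxylate turns 5 into a donor/acceptor vinylcarbenoid whose carbene carbon (C8, bearing the ester carbon C14) adds to the only unhindered π bond of 3, the vinyl group C6=C7, in a concerted asynchronous cyclopropanation that places the cyclopentenyl group cis to the carbenoid vinyl group (6). 6 then undergoes a Cope rearrangement through the boat transition state, the only one open to a cis-divinylcyclopropane: the C6–C8 bond breaks and C1 bonds to C10, so the seven-membered ring is closed by a [3,3]-sigmatropic ring expansion of the three-membered ring, that is by pericyclic bond formation between the two alkene termini. The closest known reaction type is the enantioselective formal [4+3] cycloaddition of vinyldiazoacetates with 1,3-dienes under Rh2(DOSP)4 catalysis, including dienes whose fully substituted terminus ends as a quaternary carbon. The only new stereocentre, C1, is formed in the Cope step but is dictated by the configuration of 6, because the ring fixes the C15 methyl group in the inside position of the boat and the cyclopropane fixes which face of C1 meets C10; the configuration of 6 is set by the chiral catalyst, so C1 is under catalyst control, and the (S)-catalyst is predicted to give (1S,2S)-6 and hence (R)-C1. The step needs site selectivity (vinyl group over the tetrasubstituted ring alkene, secured by sterics and by the electrophilic carbenoid), cis selectivity in the cyclopropanation (typical of donor/acceptor carbenoids in a hydrocarbon solvent) and face selectivity (catalyst). Because the methyl group points at the cyclopropane CH2 in the boat, the rearrangement needs heating, which 6 should tolerate since no hydrogen is placed for a competing retro-ene shift.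

Step 5
Reactants: 7 methyl (3a'R)-3a'-methyl-2',3',3a',4'-tetrahydro-7'H-spiro[1,3-dioxolane-2,1'-azulene]-6'-carboxylate
Product: 8 methyl (3a'R,8'S,8a'S)-8'-hydroxy-3a'-methyl-2',3',3a',4',8',8a'-hexahydro-7'H-spiro[1,3-dioxolane-2,1'-azulene]-6'-carboxylate (6α-OH, 5α-H, trans-fused)
Conditions: BH3·THF (1.1 equiv), THF, −10 to 0 °C; then 30% H2O2, pH 7 phosphate buffer, 0 °C to rt
Reagents that add atoms: hydrogen peroxide, OO
Why: Hydroboration–oxidation: boron adds to C6 (the CH end) and hydrogen to C5 in a syn four-centre addition, and the electron-poor enoate C8=C9 reacts more slowly. In the half-chair of the cyclohepta-1,4-diene the C15 methyl group stands almost perpendicular to the C5=C6 plane on the β-face, so borane should enter from the α-face and set H-5 trans to the methyl group and the 6α-hydroxyl together; the oxidation goes with retention.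

Step 6
Reactants: 8 methyl (3a'R,8'S,8a'S)-8'-hydroxy-3a'-methyl-2',3',3a',4',8',8a'-hexahydro-7'H-spiro[1,3-dioxolane-2,1'-azulene]-6'-carboxylate
Product: 9 (3a'R,8'S,8a'S)-6'-(hydroxymethyl)-3a'-methyl-2',3',3a',4',8',8a'-hexahydro-7'H-spiro[1,3-dioxolane-2,1'-azulen]-8'-ol
Conditions: iBu2AlH (4 equiv), CH2Cl2, −78 to 0 °C; aqueous potassium sodium tartrate
Reagents that add atoms: none
Why: iBu2AlH reduces the α,β-unsaturated ester by 1,2-addition to the primary allylic alcohol; the ketal, the alkene position and the stereocentres are untouched.

Step 7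
Reactants: 9 (3a'R,8'S,8a'S)-6'-(hydroxymethyl)-3a'-methyl-2',3',3a',4',8',8a'-hexahydro-7'H-spiro[1,3-dioxolane-2,1'-azulen]-8'-ol
Product: 10 (3a'R,8'S,8a'S)-3a'-methyl-6'-[(phenylsulfanyl)methyl]-2',3',3a',4',8',8a'-hexahydro-7'H-spiro[1,3-dioxolane-2,1'-azulen]-8'-ol
Conditions: PhSSPh, PBu3, pyridine, 0 °C to rt
Reagents that add atoms: diphenyl disulfide, c1ccccc1SSc1ccccc1
Why: Hata-type sulfenylation: the phosphine–disulfide pair activates the primary allylic alcohol as an alkoxyphosphonium ion that thiolate displaces by SN2; the hindered secondary C6 hydroxyl does not react and no stereocentre is touched.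

Step 8
Reactants: 10 (3a'R,8'S,8a'S)-3a'-methyl-6'-[(phenylsulfanyl)methyl]-2',3',3a',4',8',8a'-hexahydro-7'H-spiro[1,3-dioxolane-2,1'-azulen]-8'-ol
Product: 11 (3aR,8S,8aS)-8-hydroxy-3a-methyl-6-[(phenylsulfanyl)methyl]-3,3a,4,7,8,8a-hexahydroazulen-1(2H)-one (C4 ketone)
Conditions: PPTS (cat.), acetone/H2O (10:1), 40 °C
Reagents that add atoms: water, O
Why: Acid-catalysed hydrolysis of the dioxolane under conditions mild enough to avoid dehydration of the β-hydroxy ketone and enolisation at C5; no stereocentre changes.

Step 9
Reactants: 11 (3aR,8S,8aS)-8-hydroxy-3a-methyl-6-[(phenylsulfanyl)methyl]-3,3a,4,7,8,8a-hexahydroazulen-1(2H)-one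
Product: 12 (1R,3aR,8S,8aS)-3a-methyl-6-[(phenylsulfanyl)methyl]-1-(propan-2-yl)-1,2,3,3a,4,7,8,8a-octahydroazulene-1,8-diol (4β-OH, 4α-isopropyl)
Conditions: iPrMgCl (3.5 equiv), anhydrous CeCl3 (3.5 equiv), THF, −78 to −40 °C; aq. NH4Cl
Reagents that add atoms: isopropylmagnesium chloride, CC(C)[Mg]Cl
Why: Organocerium 1,2-addition, chosen because the reagent is weakly basic and should neither enolise nor reduce the hindered cyclopentanone. The nucleophile attacks C4 anti to the C6-bearing substituent on the adjacent C5 and anti to the 1,3-related C15 methyl group, that is from the α-face, which gives the 4β-hydroxyl (4R).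

Step 10
Reactants: 13 vanillic acid (4-hydroxy-3-methoxybenzoic acid)
Product: 14 4-acetoxy-3-methoxybenzoic acid
Conditions: Ac2O, pyridine, rt; then H2O
Reagents that add atoms: acetic anhydride, CC(=O)OC(C)=O
Why: Acetylation of the phenol (the mixed anhydride at the acid is hydrolysed on aqueous work-up); the acetate blocks the phenol during acyl chloride formation and peracid oxidation and is removed by the amine of the last step.

Step 11
Reactants: 12 (1R,3aR,8S,8aS)-3a-methyl-6-[(phenylsulfanyl)methyl]-1-(propan-2-yl)-1,2,3,3a,4,7,8,8a-octahydroazulene-1,8-diol; 14 4-acetoxy-3-methoxybenzoic acid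
Product: 16 (3R,3aS,4S,8aR)-3-hydroxy-8a-methyl-6-[(phenylsulfanyl)methyl]-3-(propan-2-yl)-1,2,3,3a,4,5,8,8a-octahydroazulen-4-yl 4-acetoxy-3-methoxybenzoate, via acyl chloride 15 (not isolated)
Conditions: 14, (COCl)2, DMF (cat.), CH2Cl2, 0 °C to rt, concentrate; then 12, Et3N, DMAP, CH2Cl2, 0 to 40 °C
Reagents that add atoms: none
Why: Acyl chloride formation followed by DMAP-catalysed acylation; only the secondary C6 hydroxyl reacts, the tertiary C4 hydroxyl is inert, and the configuration at C6 is retained.

Step 12
Reactants: 16 (3R,3aS,4S,8aR)-3-hydroxy-8a-methyl-6-[(phenylsulfanyl)methyl]-3-(propan-2-yl)-1,2,3,3a,4,5,8,8a-octahydroazulen-4-yl 4-acetoxy-3-methoxybenzoate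
Product: 17 (3R,3aS,4S,8aR)-6-[(benzenesulfinyl)methyl]-3-hydroxy-8a-methyl-3-(propan-2-yl)-1,2,3,3a,4,5,8,8a-octahydroazulen-4-yl 4-acetoxy-3-methoxybenzoate (both configurations at sulfur)
Conditions: mCPBA (1.0 equiv), CH2Cl2, −78 °C
Reagents that add atoms: 3-chloroperoxybenzoic acid, OOC(=O)c1cccc(Cl)c1
Why: Oxidation of the sulfide to the sulfoxide is far faster than epoxidation of the trisubstituted alkene at low temperature with one equivalent of peracid; the mixture of sulfur epimers is of no consequence because sulfur is lost in the next step.

Step 13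
Reactants: 17 (3R,3aS,4S,8aR)-6-[(benzenesulfinyl)methyl]-3-hydroxy-8a-methyl-3-(propan-2-yl)-1,2,3,3a,4,5,8,8a-octahydroazulen-4-yl 4-acetoxy-3-methoxybenzoate
Product: 20 (3R,3aS,4S,7S,8aR)-3,7-dihydroxy-8a-methyl-6-methylidene-3-(propan-2-yl)decahydroazulen-4-yl 4-hydroxy-3-methoxybenzoate (target), via phenol sulfoxide 18 (not isolated), via allylic sulfenate 19 (not isolated)
Conditions: piperidine (10 equiv), MeOH, rt to 50 °C
Reagents that add atoms: none
Why: Piperidine first cleaves the aryl acetate by aminolysis (18); the allylic sulfoxide then equilibrates by a reversible [2,3]-sigmatropic shift with sulfenate 19 (Mislow–Evans rearrangement), which the amine traps at sulfur, so oxygen ends on C9 and the double bond moves to C8=C14. Oxygen should be delivered to the α-face of C9, away from the pseudo-axial C15 methyl group in a 1,3-relation on the β-face, which gives 9S; the hindered C6 benzoate should survive.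

## Compound list

1 | 2-bromo-3-methylcyclopent-2-en-1-one | CC1=C(Br)C(=O)CC1 | starting material
2 | 6-bromo-7-methyl-1,4-dioxaspiro[4.4]non-6-ene | CC1=C(Br)C2(CC1)OCCO2 | intermediate
3 | 6-ethenyl-7-methyl-1,4-dioxaspiro[4.4]non-6-ene | C=CC1=C(C)CCC12OCCO2 | intermediate
4 | methyl but-3-enoate | C=CCC(=O)OC | starting material
5 | methyl 2-diazobut-3-enoate | C=CC(=[N+]=[N-])C(=O)OC | intermediate
6 | methyl (1S,2S)-1-ethenyl-2-(7-methyl-1,4-dioxaspiro[4.4]non-6-en-6-yl)cyclopropane-1-carboxylate (vinyl and cyclopentenyl cis) | COC(=O)[C@]1(C=C)C[C@H]1C1=C(C)CCC12OCCO2 | intermediate (not isolated)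
7 | methyl (3a'R)-3a'-methyl-2',3',3a',4'-tetrahydro-7'H-spiro[1,3-dioxolane-2,1'-azulene]-6'-carboxylate | COC(=O)C1=CC[C@@]2(C)CCC3(OCCO3)C2=CC1 | intermediate
8 | methyl (3a'R,8'S,8a'S)-8'-hydroxy-3a'-methyl-2',3',3a',4',8',8a'-hexahydro-7'H-spiro[1,3-dioxolane-2,1'-azulene]-6'-carboxylate | COC(=O)C1=CC[C@@]2(C)CCC3(OCCO3)[C@@H]2[C@@H](O)C1 | intermediate
9 | (3a'R,8'S,8a'S)-6'-(hydroxymethyl)-3a'-methyl-2',3',3a',4',8',8a'-hexahydro-7'H-spiro[1,3-dioxolane-2,1'-azulen]-8'-ol | OCC1=CC[C@@]2(C)CCC3(OCCO3)[C@@H]2[C@@H](O)C1 | intermediate
10 | (3a'R,8'S,8a'S)-3a'-methyl-6'-[(phenylsulfanyl)methyl]-2',3',3a',4',8',8a'-hexahydro-7'H-spiro[1,3-dioxolane-2,1'-azulen]-8'-ol | c1ccccc1SCC1=CC[C@@]2(C)CCC3(OCCO3)[C@@H]2[C@@H](O)C1 | intermediate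
11 | (3aR,8S,8aS)-8-hydroxy-3a-methyl-6-[(phenylsulfanyl)methyl]-3,3a,4,7,8,8a-hexahydroazulen-1(2H)-one | c1ccccc1SCC1=CC[C@@]2(C)CCC(=O)[C@@H]2[C@@H](O)C1 | intermediate
12 | (1R,3aR,8S,8aS)-3a-methyl-6-[(phenylsulfanyl)methyl]-1-(propan-2-yl)-1,2,3,3a,4,7,8,8a-octahydroazulene-1,8-diol | c1ccccc1SCC1=CC[C@@]2(C)CC[C@@](O)(C(C)C)[C@@H]2[C@@H](O)C1 | intermediate
13 | vanillic acid (4-hydroxy-3-methoxybenzoic acid) | COc1cc(ccc1O)C(O)=O | starting material
14 | 4-acetoxy-3-methoxybenzoic acid | COc1cc(ccc1OC(C)=O)C(O)=O | intermediate
15 | 4-acetoxy-3-methoxybenzoyl chloride | COc1cc(ccc1OC(C)=O)C(Cl)=O | intermediate (not isolated)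
16 | (3R,3aS,4S,8aR)-3-hydroxy-8a-methyl-6-[(phenylsulfanyl)methyl]-3-(propan-2-yl)-1,2,3,3a,4,5,8,8a-octahydroazulen-4-yl 4-acetoxy-3-methoxybenzoate | c1ccccc1SCC1=CC[C@@]2(C)CC[C@@](O)(C(C)C)[C@@H]2[C@@H](OC(=O)c3ccc(OC(C)=O)c(OC)c3)C1 | intermediate
17 | (3R,3aS,4S,8aR)-6-[(benzenesulfinyl)methyl]-3-hydroxy-8a-methyl-3-(propan-2-yl)-1,2,3,3a,4,5,8,8a-octahydroazulen-4-yl 4-acetoxy-3-methoxybenzoate (sulfur epimers) | O=S(c1ccccc1)CC1=CC[C@@]2(C)CC[C@@](O)(C(C)C)[C@@H]2[C@@H](OC(=O)c3ccc(OC(C)=O)c(OC)c3)C1 | intermediate
18 | (3R,3aS,4S,8aR)-6-[(benzenesulfinyl)methyl]-3-hydroxy-8a-methyl-3-(propan-2-yl)-1,2,3,3a,4,5,8,8a-octahydroazulen-4-yl 4-hydroxy-3-methoxybenzoate | O=S(c1ccccc1)CC1=CC[C@@]2(C)CC[C@@](O)(C(C)C)[C@@H]2[C@@H](OC(=O)c3ccc(O)c(OC)c3)C1 | intermediate (not isolated)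
19 | (3R,3aS,4S,7S,8aR)-3-hydroxy-8a-methyl-6-methylidene-7-[(phenylsulfanyl)oxy]-3-(propan-2-yl)decahydroazulen-4-yl 4-hydroxy-3-methoxybenzoate | C=C1[C@@H](OSc4ccccc4)C[C@@]2(C)CC[C@@](O)(C(C)C)[C@@H]2[C@@H](OC(=O)c3ccc(O)c(OC)c3)C1 | intermediate (not isolated)
20 | (3R,3aS,4S,7S,8aR)-3,7-dihydroxy-8a-methyl-6-methylidene-3-(propan-2-yl)decahydroazulen-4-yl 4-hydroxy-3-methoxybenzoate | C=C1[C@@H](O)C[C@@]2(C)CC[C@@](O)(C(C)C)[C@@H]2[C@@H](OC(=O)c3ccc(O)c(OC)c3)C1 | target

## Step count and least certain steps

Total steps: 13. Longest linear sequence: 11 (steps 1, 2, 4, 5, 6, 7, 8, 9, 11, 12, 13).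

**Step 4 (key step).** The most likely failures are a slow Cope rearrangement, because the C15 methyl group must point at the cyclopropane CH2 in the boat and long heating opens other pathways; loss of the unstabilised diazo ester by electrocyclisation before it meets the catalyst; and incomplete asymmetric induction with an unsubstituted vinylcarbenoid. The fallback sets out from 3 and changes the carbenoid class and the oxidation level at which the ring is built. Diazo ester 5 is replaced by the isolable, donor-stabilised methyl 3-[(tert-butyldimethylsilyl)oxy]-2-diazobut-3-enoate F1, made from methyl 2-diazo-3-oxobutanoate with TBSOTf and Et3N. The catalyst is replaced by Rh2(S-PTAD)4 [dirhodium tetrakis((S)-(1-adamantyl)(phthalimido)acetate)] or its enantiomer, the combination with the closest precedent for [4+3] reactions that create quaternary carbons. The resulting C9-silyloxy analogue of 7, methyl (3a'R)-5'-[(tert-butyldimethylsilyl)oxy]-3a'-methyl-2',3',3a',4'-tetrahydro-7'H-spiro[1,3-dioxolane-2,1'-azulene]-6'-carboxylate F2, is converted with CsF and PhNTf2 into the enol triflate F3. Reduction of F3 with Pd(OAc)2, PPh3, HCO2H and Bu3N removes the extra oxygen, and the sequence comes back to the route at 7.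

**Step 5.** The most likely failures are poor discrimination between the two faces of the C5=C6 bond (the ring CH2 at C10 competes with the C15 methyl group as the shielding element) and a second, intramolecular B–H addition to the enoate. The fallback sets out from 7 and separates the two stereocentres. Epoxidation of the electron-rich C5=C6 bond with mCPBA and NaHCO3 gives the 5,6-epoxide F4. Reductive opening with Cp2TiCl (from Cp2TiCl2 and Zn dust, trivalent titanium) and 1,4-cyclohexadiene breaks the C5–O bond to give the tertiary C5 radical. Hydrogen-atom transfer to that radical should favour the trans ring fusion, and the sequence comes back to the route at 8.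

**Step 9.** The most likely failures are enolisation or retro-aldol opening of the β-hydroxy ketone, reduction by β-hydride transfer from the isopropyl reagent, and epimerisation at C5. The fallback sets out from 11 and uses an sp2 nucleophile without β-hydrogens that is less basic. Addition of isopropenylmagnesium bromide with CeCl3 gives the isopropenyl carbinol F5. Diimide (potassium azodicarboxylate, AcOH) then reduces the 1,1-disubstituted alkene in preference to the trisubstituted ring alkene and is not poisoned by the thioether, and the sequence comes back to the route at 12.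

**Step 13.** The most likely failures are delivery of oxygen to the β-face of C9 in the [2,3] shift and slow trapping because the sulfoxide–sulfenate equilibrium lies far on the sulfoxide side. The fallback sets out from 17 and corrects the stereocentre by substitution. Trapping with P(OMe)3 in MeOH keeps the aryl acetate; if the 9β-alcohol F6 (the 9-epimer of O-acetylated 20) is the main product, a Mitsunobu reaction with 4-nitrobenzoic acid, PPh3 and DIAD inverts C9 to the 9α-(4-nitrobenzoate) F7. K2CO3 in MeOH then removes the nitrobenzoate and the aryl acetate, and the sequence comes back to the route at 20.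

## Further compounds

F1 | step 4 | methyl 3-[(tert-butyldimethylsilyl)oxy]-2-diazobut-3-enoate | C=C(O[Si](C)(C)C(C)(C)C)C(=[N+]=[N-])C(=O)OC
F2 | step 4 | methyl (3a'R)-5'-[(tert-butyldimethylsilyl)oxy]-3a'-methyl-2',3',3a',4'-tetrahydro-7'H-spiro[1,3-dioxolane-2,1'-azulene]-6'-carboxylate | COC(=O)C1=C(O[Si](C)(C)C(C)(C)C)C[C@@]2(C)CCC3(OCCO3)C2=CC1
F3 | step 4 | methyl (3a'R)-3a'-methyl-5'-[(trifluoromethanesulfonyl)oxy]-2',3',3a',4'-tetrahydro-7'H-spiro[1,3-dioxolane-2,1'-azulene]-6'-carboxylate | COC(=O)C1=C(OS(=O)(=O)C(F)(F)F)C[C@@]2(C)CCC3(OCCO3)C2=CC1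
F4 | step 5 | 5α,6α-epoxide of 7 (daucane numbering; epoxide oxygen on the face opposite C15) | COC(=O)C1=CC[C@@]2(C)CCC3(OCCO3)[C@@]24O[C@H]4C1
F5 | step 9 | 4α-(prop-1-en-2-yl) analogue of 12 (4β-OH, 6α-OH, C14 phenyl thioether) | c1ccccc1SCC1=CC[C@@]2(C)CC[C@@](O)(C(C)=C)[C@@H]2[C@@H](O)C1
F6 | step 13 | 9-epimer (9β-OH) of the phenol O-acetate of 20 | C=C1[C@H](O)C[C@@]2(C)CC[C@@](O)(C(C)C)[C@@H]2[C@@H](OC(=O)c3ccc(OC(C)=O)c(OC)c3)C1
F7 | step 13 | 9α-(4-nitrobenzoate) of the phenol O-acetate of 20 | C=C1[C@@H](OC(=O)c4ccc(cc4)[N+](=O)[O-])C[C@@]2(C)CC[C@@](O)(C(C)C)[C@@H]2[C@@H](OC(=O)c3ccc(OC(C)=O)c(OC)c3)C1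
A1 | alternative 1 | metathesis diene: cyclopentane with C1 methyl and allyl, C4 hydroxyl and isopropyl, and a (1S)-1-hydroxy-3-methylbut-3-enyl chain on C5, configured as the target at C1, C4, C5, C6 | C=CC[C@@]1(C)CC[C@@](O)(C(C)C)[C@@H]1[C@@H](O)CC(C)=C
A2 | alternative 1 | dauc-8-ene-4β,6α-diol | CC1=CC[C@@]2(C)CC[C@@](O)(C(C)C)[C@@H]2[C@@H](O)C1
A3 | alternative 2 | cis-fused 10-methyldecalin-4,5-diol 4-methanesulfonate with C3 as ethylene ketal (decalin numbering; mesylate, hydroxyl and methyl all cis) | C[C@]12CCC3(OCCO3)[C@H](OS(C)(=O)=O)[C@@]1(O)CCCC2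
A4 | alternative 2 | trans-fused 1-methylbicyclo[5.3.0]decan-6-one with C4 as ethylene ketal (daucane numbering) | C1CC[C@@]2(C)CCC3(OCCO3)[C@@H]2C(=O)C1
A5 | alternative 3 | (S)-terpinen-4-ol | CC1=CC[C@](O)(C(C)C)CC1
A6 | alternative 3 | (R)-5-hydroxy-2-methyl-5-(propan-2-yl)cyclopent-1-ene-1-carbaldehyde | CC1=C(C=O)[C@](O)(C(C)C)CC1
A7 | alternative 3 | bromo-aldehyde for ring closure: cyclopentane with C1 methyl and 2-oxoethyl, C4 hydroxyl and isopropyl, and a (1S)-3-bromo-1-[(tert-butyldimethylsilyl)oxy]but-3-enyl chain on C5 | O=CC[C@@]1(C)CC[C@@](O)(C(C)C)[C@@H]1[C@@H](O[Si](C)(C)C(C)(C)C)CC(Br)=C
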